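**Retrosynthetic overview**
1. Target 22 ⇐ 8β-alcohol 18 (angeloylation last) ⇐ TMS-ketal macrolactone 16.
2. Third ring (furanone): transannular attack of the C10 hydroxyl on C3 of 10-hydroxy-ynone 17, the dehydrated equivalent of the biosynthetic 10-hydroxy-1,3-dione/3,10-hemiketal.
3. First and second rings in one operation: the C6–C7 bond (the bond made by germacrene synthase) by umpolung of vinyl epoxide 13 onto the C6 aldehyde, then 6,12-lactonisation with the 8-OH left free (as in eupatolide).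
4. 13 ⇐ enynol 10 + epoxy-dioxolanone 9 (C1–C2 bond); 9 ⇐ L-lactic acid (C10), propargyl bromide and methyl 2-bromoacrylate, with C8 set by Shi epoxidation.
5. Ring order: 10-membered carbocycle → γ-lactone → furanone.

Assumption: the target is taken exactly as the given SMILES, i.e. (6R,7R,8R,10R,11S) with a (Z)-2-methylbut-2-enoate (angelate) ester; germacrane numbering is used for the macrocycles (C1 furanone C=O, C3/C10 ether carbons, C6 lactone O–CH, C8 ester carbinol, C12 lactone C=O).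

**Step 1**
Reactants: 1 (S)-lactic acid; 2 pivalaldehyde
Product: 3 (2S,5S)-2-tert-butyl-5-methyl-1,3-dioxolan-4-one
Conditions: TsOH·H2O (cat.), H2SO4 (cat.), pentane, reflux, Dean–Stark; recrystallise (pentane/Et2O, −78 °C)
Reagents that add atoms: none
Why: Acid-catalysed acetalisation (Seebach self-regeneration of stereocentres) leaves the lactate centre untouched, and the acetal carbon equilibrates to the cis (2S) isomer, which is purified by crystallisation.

**Step 2**
Reactants: 3 (2S,5S)-2-tert-butyl-5-methyl-1,3-dioxolan-4-one; 4 propargyl bromide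
Product: 5 (2S,5R)-2-tert-butyl-5-methyl-5-(prop-2-yn-1-yl)-1,3-dioxolan-4-one
Conditions: LDA (1.1 equiv), THF, −78 °C; then 4, −78 → −30 °C
Reagents that add atoms: none
Why: Seebach enolate alkylation occurs anti to the tert-butyl group (net retention), which sets the quaternary carbinol carbon that becomes C10 (R) of the target.

**Step 3**
Reactants: 5 (2S,5R)-2-tert-butyl-5-methyl-5-(prop-2-yn-1-yl)-1,3-dioxolan-4-one; 6 methyl 2-bromoacrylate
Product: 8 methyl (3E)-5-[(2S,4R)-2-tert-butyl-4-methyl-5-oxo-1,3-dioxolan-4-yl]-2-methylidenepent-3-enoate, via alkenylzirconocene chloride 7 (not isolated)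
Conditions: Cp2Zr(H)Cl (1.2 equiv), THF, rt; then 6 (1.3 equiv), Pd(PPh3)4 (5 mol %), ZnCl2 (20 mol %), 0 °C → rt; crude diene kept cold and used at once
Reagents that add atoms: none
Why: Syn-hydrozirconation (Schwartz) puts Zr on the terminal carbon with E geometry, and Negishi-type Pd cross-coupling with the α-bromoacrylate proceeds with retention to give the E-configured 2-carbomethoxy-1,3-diene.

**Step 4**
Reactants: 8 methyl (3E)-5-[(2S,4R)-2-tert-butyl-4-methyl-5-oxo-1,3-dioxolan-4-yl]-2-methylidenepent-3-enoate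
Product: 9 methyl 2-[(2R,3R)-3-{[(2S,4R)-2-tert-butyl-4-methyl-5-oxo-1,3-dioxolan-4-yl]methyl}oxiran-2-yl]prop-2-enoate
Conditions: D-fructose-derived Shi ketone (30 mol %), Oxone, K2CO3, Bu4NHSO4 (cat.), MeCN/DMM–aq. Na2B4O7/Na2EDTA buffer, −10 → 0 °C
Reagents that add atoms: Oxone (potassium peroxymonosulfate), [K+].[O-]S(=O)(=O)OO
Why: Shi asymmetric epoxidation attacks only the electron-rich E-1,2-disubstituted alkene (the acrylate C=C is inert to the dioxirane), and the spiro transition state gives the (R,R)-epoxide, which sets C8 (R).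

**Step 5**
Reactants: 9 methyl 2-[(2R,3R)-3-{[(2S,4R)-2-tert-butyl-4-methyl-5-oxo-1,3-dioxolan-4-yl]methyl}oxiran-2-yl]prop-2-enoate; 10 (Z)-3-methylpent-2-en-4-yn-1-ol
Product: 12 methyl 2-[(2R,3R)-3-({(2S,4R,5R)-2-tert-butyl-5-[(3Z)-5-hydroxy-3-methylpent-3-en-1-yn-1-yl]-4-methyl-5-(trimethylsilyloxy)-1,3-dioxolan-4-yl}methyl)oxiran-2-yl]prop-2-enoate, via bis-TMS ether 11 (not isolated)
Conditions: 10 (1.3 equiv), n-BuLi (2.6 equiv), THF, −78 °C; add 9, −78 °C; TMSCl (4 equiv), −78 → −30 °C; aq. NaHCO3; then K2CO3 (0.1 equiv), MeOH, −20 → 0 °C, 15 min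
Reagents that add atoms: chlorotrimethylsilane, C[Si](C)(C)Cl
Why: The O,C-dilithiated enynol adds once to the activated dioxolanone carbonyl (acetylide-to-lactone addition) and the tetrahedral alkoxide is trapped as its TMS ketal, so C1 stays masked (no ketone for the later allyl-metal step) and O10 stays inside the acetal; brief methanolysis then frees only the unhindered primary silyl ether, and the new ketal centre (drawn with the alkynyl group anti to tert-butyl) is destroyed in step 9.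

**Step 6**
Reactants: 12 methyl 2-[(2R,3R)-3-({(2S,4R,5R)-2-tert-butyl-5-[(3Z)-5-hydroxy-3-methylpent-3-en-1-yn-1-yl]-4-methyl-5-(trimethylsilyloxy)-1,3-dioxolan-4-yl}methyl)oxiran-2-yl]prop-2-enoate
Product: 13 methyl 2-[(2R,3R)-3-({(2S,4R,5R)-2-tert-butyl-4-methyl-5-[(3Z)-3-methyl-5-oxopent-3-en-1-yn-1-yl]-5-(trimethylsilyloxy)-1,3-dioxolan-4-yl}methyl)oxiran-2-yl]prop-2-enoate
Conditions: MnO2 (20 equiv), CH2Cl2, rt, dark
Reagents that add atoms: none
Why: Neutral MnO2 oxidation of the primary allylic alcohol gives the (Z)-enynal without touching the silyl ketal, the epoxide or the Z geometry.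

**Step 7**
Reactants: 13 methyl 2-[(2R,3R)-3-({(2S,4R,5R)-2-tert-butyl-4-methyl-5-[(3Z)-3-methyl-5-oxopent-3-en-1-yn-1-yl]-5-(trimethylsilyloxy)-1,3-dioxolan-4-yl}methyl)oxiran-2-yl]prop-2-enoate
Product: 15 (6R,7R,8R)-8-hydroxy-11(13)-en-6,12-olide macrocycle (C1–C10 carbocycle; C1/C10 held as the 2-tert-butyl-1,3-dioxolane TMS ketal; C2≡C3; 4Z), via hydroxy ester 14 (not isolated)
Conditions: Pd(PPh3)4 (10 mol %), InI (2.5 equiv), THF/HMPA (4:1), 13 added over 10 h (final 2 mM), rt; pH 7 buffer; then 2-hydroxypyridine (20 mol %), PhMe, 50 °C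
Reagents that add atoms: none
Why: Proposed new method: Pd(0) ionises the vinyl oxirane to a 2-carbomethoxy π-allyl-Pd alkoxide and InI reduces it to a (Z)-allylindium(III) held in a six-membered oxa-indacycle by the C8 alkoxide (C9 pseudo-equatorial), which adds through its γ-carbon C7 to the tethered C6 aldehyde on the indium face and so fixes C7 (R) from C8, while the rigid enyne tether should place C5 anti to C8 and give, after the C6 alkoxide closes on the ester, the trans 6,12-lactone (C6 R) with the 8β-OH left free (as 8β-hydroxy-germacrene acid gives eupatolide); the closest known reactions are the Pd/InI umpolung allylation of aldehydes with vinyl oxiranes and the Cr- or In-mediated Barbier macrolactonisation of 2-(bromomethyl)acrylates.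

**Step 8**
Reactants: 15 (6R,7R,8R)-8-hydroxy-11(13)-en-6,12-olide macrocycle (TMS-ketal dioxolane; C2≡C3; 4Z)
Product: 16 (6R,7R,8R,11S)-8-hydroxy-11,13-dihydro-6,12-olide macrocycle (TMS-ketal dioxolane; C2≡C3; 4Z)
Conditions: [(Ph3P)CuH]6 (0.5 equiv), wet degassed toluene, 0 °C → rt; pH 7 buffer; then DBU (0.2 equiv), CH2Cl2, rt
Reagents that add atoms: none
Why: Stryker conjugate reduction hits the only Michael acceptor present (the exo-methylene lactone; the ynone is still masked), and protonation followed by DBU equilibration gives the more stable 11α-methyl epimer (methyl trans to C8 on the lactone), i.e. 11S.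

**Step 9**
Reactants: 16 (6R,7R,8R,11S)-8-hydroxy-11,13-dihydro-6,12-olide macrocycle (TMS-ketal dioxolane; C2≡C3; 4Z)
Product: 18 (6R,7R,8R,10R,11S)-8-hydroxy-1-oxo-3,10-epoxygermacra-2,4(Z)-dien-6,12-olide, via hydroxy ynone 17 (not isolated)
Conditions: PPTS (0.2 equiv), MeOH, 0 °C; concentrate; Ph3PAuNTf2 (5 mol %), CH2Cl2, rt
Reagents that add atoms: none
Why: Methanolysis of the TMS ketal lets the hemiketal collapse with loss of pivalaldehyde to the 10-hydroxy-ynone, and gold(I) π-activation then drives the transannular 5-endo-dig attack of the C10 hydroxyl on C3 (Au-catalysed α′-hydroxy-ynone to 3(2H)-furanone cyclisation), with C10 unchanged because only its O–H bond reacts.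

**Step 10**
Reactants: 18 (6R,7R,8R,10R,11S)-8-hydroxy-1-oxo-3,10-epoxygermacra-2,4(Z)-dien-6,12-olide; 19 angelic acid; 20 2,4,6-trichlorobenzoyl chloride
Product: 22 (6R,7R,8R,10R,11S)-8-[(2Z)-2-methylbut-2-enoyloxy]-1-oxo-3,10-epoxygermacra-2,4(Z)-dien-6,12-olide (CNP0278264.1), via mixed anhydride 21 (not isolated)
Conditions: 19 (3 equiv), 20 (3 equiv), Et3N (6 equiv), PhMe, rt, 2 h; then 18, 75 °C
Reagents that add atoms: none
Why: Yamaguchi-type esterification through the angelic/trichlorobenzoic mixed anhydride without DMAP acylates the only free (secondary) hydroxyl with retention at C8 and avoids the usual angelate-to-tiglate isomerisation.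

**Compound list**
1 | (S)-lactic acid | C[C@H](O)C(=O)O | starting material
2 | pivalaldehyde | CC(C)(C)C=O | starting material
3 | (2S,5S)-2-tert-butyl-5-methyl-1,3-dioxolan-4-one | C[C@@H]1O[C@H](C(C)(C)C)OC1=O | intermediate
4 | propargyl bromide | C#CCBr | starting material
5 | (2S,5R)-2-tert-butyl-5-methyl-5-(prop-2-yn-1-yl)-1,3-dioxolan-4-one | C#CC[C@@]1(C)O[C@H](C(C)(C)C)OC1=O | intermediate
6 | methyl 2-bromoacrylate | C=C(Br)C(=O)OC | starting material
7 | chloridobis(cyclopentadienyl){(1E)-3-[(2S,4R)-2-tert-butyl-4-methyl-5-oxo-1,3-dioxolan-4-yl]prop-1-en-1-yl}zirconium | Cl[Zr](C1C=CC=C1)(C1C=CC=C1)/C=C/C[C@@]1(C)O[C@H](C(C)(C)C)OC1=O | intermediate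
8 | methyl (3E)-5-[(2S,4R)-2-tert-butyl-4-methyl-5-oxo-1,3-dioxolan-4-yl]-2-methylidenepent-3-enoate | COC(=O)C(=C)/C=C/C[C@@]1(C)O[C@H](C(C)(C)C)OC1=O | intermediate
9 | methyl 2-[(2R,3R)-3-{[(2S,4R)-2-tert-butyl-4-methyl-5-oxo-1,3-dioxolan-4-yl]methyl}oxiran-2-yl]prop-2-enoate | COC(=O)C(=C)[C@H]1O[C@@H]1C[C@@]2(C)O[C@H](C(C)(C)C)OC2=O | intermediate
10 | (Z)-3-methylpent-2-en-4-yn-1-ol | C#C/C(C)=C\CO | starting material
11 | bis-TMS ether of 12 (primary O–SiMe3 and ketal O–SiMe3) | C[Si](C)(C)OC/C=C(/C)C#C[C@]1(O[Si](C)(C)C)O[C@@H](C(C)(C)C)O[C@]1(C)C[C@H]2O[C@@H]2C(=C)C(=O)OC | intermediate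
12 | methyl 2-[(2R,3R)-3-({(2S,4R,5R)-2-tert-butyl-5-[(3Z)-5-hydroxy-3-methylpent-3-en-1-yn-1-yl]-4-methyl-5-(trimethylsilyloxy)-1,3-dioxolan-4-yl}methyl)oxiran-2-yl]prop-2-enoate | OC/C=C(/C)C#C[C@]1(O[Si](C)(C)C)O[C@@H](C(C)(C)C)O[C@]1(C)C[C@H]2O[C@@H]2C(=C)C(=O)OC | intermediate
13 | methyl 2-[(2R,3R)-3-({(2S,4R,5R)-2-tert-butyl-4-methyl-5-[(3Z)-3-methyl-5-oxopent-3-en-1-yn-1-yl]-5-(trimethylsilyloxy)-1,3-dioxolan-4-yl}methyl)oxiran-2-yl]prop-2-enoate | O=C/C=C(/C)C#C[C@]1(O[Si](C)(C)C)O[C@@H](C(C)(C)C)O[C@]1(C)C[C@H]2O[C@@H]2C(=C)C(=O)OC | intermediate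
14 | macrocyclic diol ester: C1–C10 cyclodec-4(Z)-en-2-yne, C1/C10 fused (2S)-2-tert-butyl-1,3-dioxolane [C1 (R) OSiMe3; C10 (R) CH3], 4-methyl, (6R)-OH, (8R)-OH, (7R)-[1-(methoxycarbonyl)ethenyl] | O[C@@H]1C[C@@]2(C)O[C@H](C(C)(C)C)O[C@@]2(O[Si](C)(C)C)C#C/C(C)=C\[C@@H](O)[C@@H]1C(=C)C(=O)OC | intermediate
15 | 6,12-lactone of 14: (6R,7R,8R)-8-hydroxy-11(13)-en-6,12-olide, C1/C10 as TMS-ketal dioxolane, C2≡C3, 4Z | O[C@@H]1C[C@@]2(C)O[C@H](C(C)(C)C)O[C@@]2(O[Si](C)(C)C)C#C/C(C)=C\[C@H]3OC(=O)C(=C)[C@@H]31 | intermediate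
16 | (11S)-11,13-dihydro derivative of 15 | O[C@@H]1C[C@@]2(C)O[C@H](C(C)(C)C)O[C@@]2(O[Si](C)(C)C)C#C/C(C)=C\[C@H]3OC(=O)[C@@H](C)[C@@H]31 | intermediate
17 | (6R,7R,8R,10R,11S)-8,10-dihydroxy-1-oxogermacr-4(Z)-en-2-yn-6,12-olide | O[C@@H]1C[C@@](C)(O)C(=O)C#C/C(C)=C\[C@H]2OC(=O)[C@@H](C)[C@@H]21 | intermediate
18 | (6R,7R,8R,10R,11S)-8-hydroxy-1-oxo-3,10-epoxygermacra-2,4(Z)-dien-6,12-olide | O[C@@H]1C[C@@]2(C)OC(=CC2=O)/C(C)=C\[C@H]2OC(=O)[C@@H](C)[C@@H]21 | intermediate
19 | angelic acid, (Z)-2-methylbut-2-enoic acid | C/C=C(/C)C(=O)O | starting material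
20 | 2,4,6-trichlorobenzoyl chloride | O=C(Cl)c1c(Cl)cc(Cl)cc1Cl | starting material
21 | (Z)-2-methylbut-2-enoic 2,4,6-trichlorobenzoic anhydride | C/C=C(/C)C(=O)OC(=O)c1c(Cl)cc(Cl)cc1Cl | intermediate
22 | CNP0278264.1, (6R,7R,8R,10R,11S)-8-angeloyloxy-1-oxo-3,10-epoxygermacra-2,4(Z)-dien-6,12-olide | C/C=C(/C)C(=O)O[C@@H]1C[C@@]2(C)OC(=CC2=O)/C(C)=C\[C@H]2OC(=O)[C@@H](C)[C@@H]21 | target

**Totals**
Total step count: 10. Longest linear sequence: 10 steps (1 → 22).

**Three steps most likely to fail, with fallbacks**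

Step 7 (macrocyclisation). Risks are oligomerisation, the C6 epimer (cis-lactone), and Pd-side reactions of the zwitterion. The fallback sets out from 13: MgBr2·OEt2 opens the oxirane in the SN2′ sense and the magnesium alkoxide is silylated in situ (TMS-imidazole) to give the (Z)-2-(bromomethyl)enoate with C8–OTMS, allylic bromide F1. CrCl2 in THF/DMF at high dilution then effects a Nozaki–Hiyama/Barbier macro-allylation through a non-chelated (E)-allylchromium, the established route to trans α-methylene lactones, giving 8-O-TMS macrolactone F2. Stryker reduction as in step 8 gives dihydro 8-O-TMS macrolactone F3, and the step 9 conditions remove both silyl groups and close the furanone, so the route is rejoined at 18.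

Step 5 (acetylide addition with silyl-ketal trapping). Risks are collapse of the tetrahedral adduct before silylation and loss of the ketal during the selective desilylation. The fallback sets out from 9: the same dilithio-enynol addition is quenched with AcOH so that pivalaldehyde is lost and the free 10-hydroxy-ynone forms, and 1.0 equiv of Et2NH at 0 °C converts it into the vinylogous amide enaminone diol F4, whose C1 carbonyl no longer reacts with allyl-metals. MnO2 gives enaminone enal F5, the step 7 conditions give enaminone macrolactone F6, and Stryker reduction gives dihydro enaminone macrolactone F7. Aqueous AcOH/THF then hydrolyses the enaminone to the 10-hydroxy-1,3-dione, which undergoes transannular hemiketalisation–dehydration (Jackson–Raphael furanone synthesis), and the route is rejoined at 18.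

Step 3 (hydrozirconation/Negishi to a dimerisation-prone diene). The fallback sets out from 3: enolate alkylation with allyl bromide gives allyl dioxolanone F8 and ozonolysis (O3; Me2S) gives aldehyde F9. Wittig olefination with the ylide from phosphonium bromide F10 (prepared from methyl 2-(bromomethyl)acrylate and PPh3; K2CO3, then I2-catalysed E/Z equilibration) builds the same diene without organometallic intermediates, and the route is rejoined at 8.

**Further compounds**
F1 | step 7 | methyl (2Z)-2-(bromomethyl)-4-(trimethylsilyloxy)but-2-enoate carrying at C4 (R) the {(2S,4R,5R)-2-tert-butyl-4-methyl-5-[(3Z)-3-methyl-5-oxopent-3-en-1-yn-1-yl]-5-(trimethylsilyloxy)-1,3-dioxolan-4-yl}methyl group | O=C/C=C(/C)C#C[C@]1(O[Si](C)(C)C)O[C@@H](C(C)(C)C)O[C@]1(C)C[C@@H](O[Si](C)(C)C)/C=C(\CBr)C(=O)OC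
F2 | step 7 | 8-O-trimethylsilyl ether of 15 | C[Si](C)(C)O[C@@H]1C[C@@]2(C)O[C@H](C(C)(C)C)O[C@@]2(O[Si](C)(C)C)C#C/C(C)=C\[C@H]3OC(=O)C(=C)[C@@H]31
F3 | step 7 | 8-O-trimethylsilyl ether of 16 | C[Si](C)(C)O[C@@H]1C[C@@]2(C)O[C@H](C(C)(C)C)O[C@@]2(O[Si](C)(C)C)C#C/C(C)=C\[C@H]3OC(=O)[C@@H](C)[C@@H]31
F4 | step 5 | methyl 2-[(2R,3R)-3-{(2R,4E,6Z)-5-(diethylamino)-2,8-dihydroxy-2,6-dimethyl-3-oxoocta-4,6-dien-1-yl}oxiran-2-yl]prop-2-enoate | OC/C=C(/C)\C(N(CC)CC)=C/C(=O)[C@](C)(O)C[C@H]1O[C@@H]1C(=C)C(=O)OC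
F5 | step 5 | aldehyde from F4 (C6 primary alcohol oxidised to the (Z)-enal) | O=C/C=C(/C)\C(N(CC)CC)=C/C(=O)[C@](C)(O)C[C@H]1O[C@@H]1C(=C)C(=O)OC
F6 | step 5 | (6R,7R,8R,10R)-3-(diethylamino)-8,10-dihydroxy-1-oxogermacra-2,4(Z),11(13)-trien-6,12-olide | O[C@@H]1C[C@@](C)(O)C(=O)/C=C(N(CC)CC)\C(C)=C/[C@H]2OC(=O)C(=C)[C@@H]21
F7 | step 5 | (11S)-11,13-dihydro derivative of F6 | O[C@@H]1C[C@@](C)(O)C(=O)/C=C(N(CC)CC)\C(C)=C/[C@H]2OC(=O)[C@@H](C)[C@@H]21
F8 | step 3 | (2S,5R)-2-tert-butyl-5-methyl-5-(prop-2-en-1-yl)-1,3-dioxolan-4-one | C=CC[C@@]1(C)O[C@H](C(C)(C)C)OC1=O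
F9 | step 3 | 2-[(2S,4R)-2-tert-butyl-4-methyl-5-oxo-1,3-dioxolan-4-yl]acetaldehyde | O=CC[C@@]1(C)O[C@H](C(C)(C)C)OC1=O
F10 | step 3 | [2-(methoxycarbonyl)prop-2-en-1-yl]triphenylphosphonium bromide | C=C(C[P+](c1ccccc1)(c1ccccc1)c1ccccc1)C(=O)OC.[Br-]
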